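Count what is left.

| setting | gamma | alpha | cedar | alder | birch |
|---|---|---|---|---|---|
| electrophile | 10 mM | 10 mM | 10 mM | 10 mM | 10 mM |
| nucleophile | 10 mM | 10 mM | 10.0 mM | 10.0 mM | 10.0 mM |
| free base | 24 mM | 90 mM | 80.0 mM | 20.0 mM | 40.0 mM |
| remark | run made earlier | run made earlier |  |  |  |
| time |  |  | 10 d | 10 d | 10 d |

- gamma (time / d: electrophile / %, target / %): 0.500: 58, 10; 1.25: 35, 7; 2.50: 25, 5; 4.00: 18, 1; 5.00: 14, 0; 8.00: 10, 0
- alpha (time / d: electrophile / %, target / %): 0.500: 58, 1; 1.25: 36, 2; 2.50: 23, 0; 4.00: 16, 3; 5.00: 12, 2; 8.00: 5, 0

(readings scatter by 1.5 percentage points)

- part of the electrophile that has reacted at the end, cedar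
- part of the electrophile that has reacted at the end, alder
- part of the electrophile that has reacted at the end, birch
- what raising the concentration of free base from its lowest to its highest value here does to the part of the electrophile that has reacted (changes below 5 percentage points count as none) (no change / it falls / it rises)

- what has gone from electrophile into another species counts as reacted, even if it can come back

1. Electrophile and nucleophile are charged at a ratio of 1.00. The bench rule for such a second-order loss is: fraction left = 1/(1 + g·t). One over the fraction left then climbs in a straight line with time.

2. The gamma run at 5.00 d gives 1.23 d⁻¹ for g, the clearing rate, the climb per day of that line. The alpha run at 5.00 d gives 1.47 d⁻¹.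

3. At 10 d the gamma value leaves 7.53 % and the alpha value leaves 6.38 %. My reckoning is therefore about 92.5 % reacted in alder and 93.6 % in cedar. The gap of 1.2 percentage points is less than the margin of 5 points, so I expect no change.

4. The border of the rule is looked for in the gap between the runs over the scatter: 1.33 at 5.00 d and 3.33 at 8.00 d. The later ratio rests on one pair of readings, so it is no proof that the runs part. Taken from the 8.00 d readings, the rule leaves 8.16 % and 4.04 %, a gap of 4.1 points, still under the margin.

5. The forecast gives 89.5 % for alder, 93 % for birch and 95.5 % for cedar, with the trend it rises: “The runs separate late”. It differs from my reckoning on the trend.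

    electrophile + nucleophile → acid set free + target (k = 0.00158 M⁻¹ s⁻¹)
    nucleophile + acid set free ⇌ protonated nucleophile, settled at all times (K = 51300 M⁻¹)
    acid set free + free base ⇌ salt of the base, settled at all times (K = 93000 M⁻¹)
    electrophile + acid set free ⇌ idle adduct, settled at all times (K = 21600 M⁻¹)
    free base + target → over-reaction product (k = 0.00277 M⁻¹ s⁻¹)

The flasks give 91.3 % for alder, 92.3 % for birch and 92.8 % for cedar, so the trend is no change, with a change of 1.5 points. At the asked time alder holds more idle adduct than cedar, 4.09 % against 0.249 %, and that counts as reacted. The clearing rate of 1.23 d⁻¹ left 7.53 % for alder, where 8.7 % of the electrophile stands. Alder read at 4.0 d gets 16.9 % from the same rate, and that flask holds 17 %.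

(The earlier runs and the new flask come from a simulation for substances that don't exist, noise included.)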